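The route cuts C3–C4 and C1–C5. It exploits one feature: the seven-membered ring C1–C2–C3–C4–C7–C6–C5, bridged by carbonyl C8, contains a five-membered ring (C4, C7, C6, C5, C8) strapped across C4 and C5 by the three-carbon unit C3–C2–C1. One chiral dirhodium-catalysed operation, vinylcarbenoid cyclopropanation of a cyclopentadiene followed by divinylcyclopropane rearrangement, forms both bonds, the seven-membered ring and both bridgehead stereocentres. Its precursors are an achiral 3-arylcyclopentadienone dimethyl ketal and methyl 2-diazobut-3-enoate. The surviving C6=C7 styrene then accepts the resorcinol ring and hydrogen from the exo face. Oxidation at C1, olefination and demethylation complete the target.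

Key step: step 7

Numbering: C1 is the enone C=O, C2 the enone CH and C3 the alkene carbon bearing the side chain. C4 is the bridgehead on C3 and C5 the bridgehead between the two carbonyls. C6 is the CH with the catechol ring, C7 the CH with the resorcinol ring and C8 the one-carbon bridge. Exo means on the side of C8 and endo means on the side of the C1–C3 bridge. All locants in names of bicyclic compounds are these core numbers. The target is (4S,5R,6S,7S).

The DOSP catalyst is defined as the enantiomer that gives the required bridgeheads. Both antipodes are sold.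

Step 1
Reactants: 1 cyclopent-4-ene-1,3-dione
Product: 2 4,4-dimethoxycyclopent-2-en-1-one
Conditions: HC(OMe)3 (1.1 equiv), p-TsOH·H2O (2 mol %), MeOH, 0 °C to rt
Reagents that add atoms: trimethyl orthoformate, COC(OC)OC
Why: Acid-catalysed ketalisation with an orthoester as water scavenger; no enol ether can form because the enol of 1 would be a cyclopentadienone, and the remaining carbonyl, now a conjugated enone beside an electron-withdrawing ketal, reacts far more slowly, so the reaction should stop at the monoketal.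

Step 2
Reactants: 3 4-bromo-1,2-dimethoxybenzene; 2 4,4-dimethoxycyclopent-2-en-1-one
Product: 5 (±)-1-(3,4-dimethoxyphenyl)-4,4-dimethoxycyclopent-2-en-1-ol, via 3,4-dimethoxyphenyllithium 4 (not isolated)
Conditions: 3, n-BuLi (1.05 equiv), THF, −78 °C; then 2, −78 °C; H2O quench; used crude
Reagents that add atoms: none
Why: Halogen–lithium exchange followed by 1,2-addition of the hard aryllithium to the enone carbonyl at low temperature; the new carbinol centre is racemic and disappears in step 3.

Step 3
Reactants: 5 (±)-1-(3,4-dimethoxyphenyl)-4,4-dimethoxycyclopent-2-en-1-ol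
Product: 6 2-(3,4-dimethoxyphenyl)-5,5-dimethoxycyclopenta-1,3-diene
Conditions: Burgess reagent (1.3 equiv), THF, rt to 45 °C; kept cold and used at once
Reagents that add atoms: none
Why: Burgess dehydration (syn elimination of a sulfamate ester under neutral conditions) removes the tertiary allylic benzylic hydroxyl together with a hydrogen of the only neighbouring CH2, the absence of acid and free water spares the ketal, and the fully substituted ketal carbon rules out 1,5-hydrogen shifts in the diene.

Step 4
Reactants: 7 methyl acetoacetate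
Product: 8 methyl 2-diazo-3-oxobutanoate
Conditions: 4-acetamidobenzenesulfonyl azide (1.1 equiv), Et3N, MeCN, 0 °C to rt
Reagents that add atoms: 4-acetamidobenzenesulfonyl azide, CC(=O)Nc1ccc(cc1)S(=O)(=O)N=[N+]=[N-]
Why: Regitz diazo transfer onto an activated methylene group, a standard reaction of β-keto esters.

Step 5
Reactants: 8 methyl 2-diazo-3-oxobutanoate
Product: 9 (±)-methyl 2-diazo-3-hydroxybutanoate
Conditions: NaBH4, MeOH, 0 °C
Reagents that add atoms: none
Why: Chemoselective borohydride reduction of the ketone, which leaves the stabilised diazo ester intact; the racemic carbinol centre is removed in step 6.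

Step 6
Reactants: 9 (±)-methyl 2-diazo-3-hydroxybutanoate
Product: 10 methyl 2-diazobut-3-enoate
Conditions: POCl3 (1.5 equiv), Et3N (4 equiv), CH2Cl2, 0 °C; kept cold and used the same day
Reagents that add atoms: none
Why: Dehydration by O-phosphorylation and amine-induced elimination is the established access to this vinyldiazoacetate, which is used fresh because it slowly cyclises to a pyrazole.

Step 7
Reactants: 6 2-(3,4-dimethoxyphenyl)-5,5-dimethoxycyclopenta-1,3-diene; 10 methyl 2-diazobut-3-enoate
Product: 12 methyl (4S,5S)-6-(3,4-dimethoxyphenyl)-8,8-dimethoxybicyclo[3.2.1]octa-2,6-diene-3-carboxylate, via cis-divinylcyclopropane 11 (not isolated)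
Conditions: Rh2(DOSP)4 (1 mol %, the enantiomer that delivers the (4S,5S) product), 6 (1 equiv), slow addition of 10 (2.5 equiv), 2,2-dimethylbutane/toluene, −20 °C to rt
Reagents that add atoms: none
Why: Rh2(DOSP)4 expels N2 from 10, and the donor–acceptor vinylcarbenoid adds in a concerted but asynchronous way to the C4=C7 bond of 6, binding first to the diene terminus C4 and placing its vinyl group endo, which gives cis-divinylcyclopropane 11. Compound 11 undergoes a boat-shaped Cope [3,3] shift at or below room temperature in which the cyclopropane bond C3–C7 breaks, C1–C5 forms and the alkenes end at C2=C3 and C6=C7; this is the well-known tandem cyclopropanation/Cope (formal 4+3) reaction of vinyldiazoacetates with cyclopentadienes. The seven-membered ring is thus closed by sigmatropic ring expansion of the three-membered ring and not by an end-to-end cyclisation. C4 is set by the chiral prolinate ligands, which decide which enantiotopic face of the flat achiral diene meets the carbenoid, and C5 follows from C4 because the shift is suprafacial on the five-membered ring and a three-atom bridge can span only one face. Site selectivity between the two alkenes of 6 is required: these bulky carbenoids accept cis-disubstituted alkenes but are slow with alkenes that hold one substituent trans to another, as the C6 aryl group is to C8, so sterics should outweigh the electronic pull of the aryl group and send the attack to C4=C7. Chemoselectivity against ylide formation at the ketal oxygens and C–H insertion into OMe groups rests on the much faster cyclopropanation of a conjugated diene and on keeping the concentration of 10 low.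

Step 8
Reactants: 12 methyl (4S,5S)-6-(3,4-dimethoxyphenyl)-8,8-dimethoxybicyclo[3.2.1]octa-2,6-diene-3-carboxylate
Product: 13 methyl (4S,5S)-6-(3,4-dimethoxyphenyl)-8-oxobicyclo[3.2.1]octa-2,6-diene-3-carboxylate
Conditions: Amberlyst-15, acetone/H2O (10:1), rt, in the dark; product kept below 60 °C
Reagents that add atoms: water, O
Why: Acid-catalysed ketal hydrolysis with a sulfonic acid resin in wet acetone, the usual mild way to unmask bridge ketals of norbornene type, frees a flat C8 carbonyl that opens the exo face of C6=C7, and the bridgeheads cannot enolise, so C4 and C5 are safe.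

Step 9
Reactants: 13 methyl (4S,5S)-6-(3,4-dimethoxyphenyl)-8-oxobicyclo[3.2.1]octa-2,6-diene-3-carboxylate; 14 1-iodo-3,5-dimethoxybenzene
Product: 15 methyl (4S,5S,6S,7S)-6-endo-(3,4-dimethoxyphenyl)-7-exo-(3,5-dimethoxyphenyl)-8-oxobicyclo[3.2.1]oct-2-ene-3-carboxylate
Conditions: 14 (2 equiv), Pd(OAc)2 (10 mol %), AsPh3 (30 mol %), HCO2K (3 equiv), n-Bu4NCl (1 equiv), DMF, 55 °C
Reagents that add atoms: none
Why: Reductive Heck hydroarylation of a strained bicyclic alkene: oxidative addition of 14 to zerovalent palladium is followed by syn carbopalladation of C6=C7 from the exo face (open beside the flat C8 carbonyl, whereas the endo face is roofed by the C1–C2–C3 bridge), the aryl group going to unsubstituted C7 and palladium to benzylic C6 as in Heck reactions of α-substituted styrenes, and because the only β-hydrogens are anti (C7–H) or at a bridgehead (C5–H), formate-derived hydride replaces palladium with retention, setting C7 (aryl exo) and C6 (hydrogen exo, aryl endo) in one syn addition.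

Step 10
Reactants: 15 methyl (4S,5S,6S,7S)-6-endo-(3,4-dimethoxyphenyl)-7-exo-(3,5-dimethoxyphenyl)-8-oxobicyclo[3.2.1]oct-2-ene-3-carboxylate
Product: 16 methyl (4S,5R,6S,7S)-6-endo-(3,4-dimethoxyphenyl)-7-exo-(3,5-dimethoxyphenyl)-1,8-dioxobicyclo[3.2.1]oct-2-ene-3-carboxylate
Conditions: Rh2(cap)4 (dirhodium tetracaprolactamate, 1 mol %), t-BuOOH (70 % in H2O, 10 equiv), ClCH2CH2Cl, 40 °C
Reagents that add atoms: tert-butyl hydroperoxide, CC(C)(C)OO
Why: Radical allylic oxidation by the tert-butylperoxyl radical, established for converting cycloalkene-1-carboxylates and enones into their γ-oxo derivatives; C1 is the only allylic CH2, the bridgehead hydrogens at C4 and C5 cannot give conjugated radicals, and the base-free medium protects the emerging non-enolisable 1,3-diketone from retro-Claisen cleavage.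

Step 11
Reactants: 16 methyl (4S,5R,6S,7S)-6-endo-(3,4-dimethoxyphenyl)-7-exo-(3,5-dimethoxyphenyl)-1,8-dioxobicyclo[3.2.1]oct-2-ene-3-carboxylate
Product: 17 6-endo-(3,4-dimethoxyphenyl)-7-exo-(3,5-dimethoxyphenyl)-3-(hydroxymethyl)bicyclo[3.2.1]oct-2-ene-1,8-diol (C4–C7 arranged in space as in 15; carbinol centres C1 and C8 left undefined)
Conditions: i-Bu2AlH (8 equiv), CH2Cl2, −78 to 0 °C; aq. potassium sodium tartrate
Reagents that add atoms: none
Why: Exhaustive 1,2-hydride reduction of the ester and both ketones brings the ester carbon to the alcohol level and masks the base-sensitive 1,3-diketone before the only strongly basic step, and the configuration of the new carbinols is irrelevant because step 15 erases both.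

Step 12
Reactants: 17 6-endo-(3,4-dimethoxyphenyl)-7-exo-(3,5-dimethoxyphenyl)-3-(hydroxymethyl)bicyclo[3.2.1]oct-2-ene-1,8-diol
Product: 18 6-endo-(3,4-dimethoxyphenyl)-7-exo-(3,5-dimethoxyphenyl)-1,8-dihydroxybicyclo[3.2.1]oct-2-ene-3-carbaldehyde
Conditions: TEMPO (10 mol %), PhI(OAc)2 (1.1 equiv), CH2Cl2, rt
Reagents that add atoms: none
Why: Oxoammonium (TEMPO) oxidation prefers the unhindered primary allylic alcohol over the two secondary carbinols flanked by bridgeheads, and the formyl group lies trans to C1 across C2=C3, so no lactol can form.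

Step 13
Reactants: 19 3,4-dimethoxybenzyl chloride
Product: 20 diethyl (3,4-dimethoxybenzyl)phosphonate
Conditions: P(OEt)3 (neat, 1.5 equiv), 140 °C
Reagents that add atoms: triethyl phosphite, CCOP(OCC)OCC
Why: Michaelis–Arbuzov reaction of a reactive benzylic chloride.

Step 14
Reactants: 18 6-endo-(3,4-dimethoxyphenyl)-7-exo-(3,5-dimethoxyphenyl)-1,8-dihydroxybicyclo[3.2.1]oct-2-ene-3-carbaldehyde; 20 diethyl (3,4-dimethoxybenzyl)phosphonate
Product: 22 3-[(E)-2-(3,4-dimethoxyphenyl)ethenyl]-6-endo-(3,4-dimethoxyphenyl)-7-exo-(3,5-dimethoxyphenyl)bicyclo[3.2.1]oct-2-ene-1,8-diol, via potassium phosphonate carbanion 21 (not isolated)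
Conditions: 20 (4 equiv), KN(SiMe3)2 (3.9 equiv), THF, −78 °C; then 18, −78 °C to rt
Reagents that add atoms: none
Why: Horner–Wadsworth–Emmons olefination of an enal with a benzylic phosphonate gives the E-alkene, the excess carbanion covers the two free hydroxyls, and no ketone is present, so retro-aldol or retro-Claisen ring opening cannot occur.

Step 15
Reactants: 22 3-[(E)-2-(3,4-dimethoxyphenyl)ethenyl]-6-endo-(3,4-dimethoxyphenyl)-7-exo-(3,5-dimethoxyphenyl)bicyclo[3.2.1]oct-2-ene-1,8-diol
Product: 23 (4S,5R,6S,7S)-3-[(E)-2-(3,4-dimethoxyphenyl)ethenyl]-6-endo-(3,4-dimethoxyphenyl)-7-exo-(3,5-dimethoxyphenyl)bicyclo[3.2.1]oct-2-ene-1,8-dione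
Conditions: Dess–Martin periodinane (3 equiv), pyridine (buffer), CH2Cl2, 0 °C to rt
Reagents that add atoms: none
Why: Dess–Martin oxidation converts both secondary alcohols into ketones under mild, nearly neutral conditions, merging the carbinol epimers into one compound, and C5 between the two carbonyls cannot epimerise because a bridgehead enol is barred by Bredt's rule.

Step 16
Reactants: 23 (4S,5R,6S,7S)-3-[(E)-2-(3,4-dimethoxyphenyl)ethenyl]-6-endo-(3,4-dimethoxyphenyl)-7-exo-(3,5-dimethoxyphenyl)bicyclo[3.2.1]oct-2-ene-1,8-dione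
Product: 24 CNP0285027.2, (4S,5R,6S,7S)-3-[(E)-2-(3,4-dihydroxyphenyl)ethenyl]-6-endo-(3,4-dihydroxyphenyl)-7-exo-(3,5-dihydroxyphenyl)bicyclo[3.2.1]oct-2-ene-1,8-dione
Conditions: BBr3 (15 equiv), CH2Cl2, −78 to 0 °C; ice-water quench
Reagents that add atoms: none
Why: Lewis acid cleavage of all six aryl methyl ethers with BBr3, the standard last step for permethylated stilbene oligomers, proceeds under acidic, non-nucleophilic conditions that the dienone and the non-enolisable diketone should tolerate and that touch none of the four stereocentres.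

Compound list
1 | cyclopent-4-ene-1,3-dione | O=C1C=CC(=O)C1 | starting material
2 | 4,4-dimethoxycyclopent-2-en-1-one | O=C1C=CC(OC)(OC)C1 | intermediate
3 | 4-bromo-1,2-dimethoxybenzene | COc1ccc(Br)cc1OC | starting material
4 | 3,4-dimethoxyphenyllithium | [Li]c1ccc(OC)c(OC)c1 | intermediate
5 | (±)-1-(3,4-dimethoxyphenyl)-4,4-dimethoxycyclopent-2-en-1-ol | COC1(OC)C=CC(O)(c2ccc(OC)c(OC)c2)C1 | intermediate
6 | 2-(3,4-dimethoxyphenyl)-5,5-dimethoxycyclopenta-1,3-diene | COC1(OC)C=CC(c2ccc(OC)c(OC)c2)=C1 | intermediate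
7 | methyl acetoacetate | CC(=O)CC(=O)OC | starting material
8 | methyl 2-diazo-3-oxobutanoate | CC(=O)C(=[N+]=[N-])C(=O)OC | intermediate
9 | (±)-methyl 2-diazo-3-hydroxybutanoate | CC(O)C(=[N+]=[N-])C(=O)OC | intermediate
10 | methyl 2-diazobut-3-enoate | C=CC(=[N+]=[N-])C(=O)OC | intermediate
11 | cis-divinylcyclopropane (cyclopropane C3–C4–C7 fused to the five-membered ring; ethenyl on C3 endo, CO2Me exo) | C=C[C@@]1(C(=O)OC)[C@H]2C(OC)(OC)C=C(c3ccc(OC)c(OC)c3)[C@@H]12 | intermediate
12 | methyl (4S,5S)-6-(3,4-dimethoxyphenyl)-8,8-dimethoxybicyclo[3.2.1]octa-2,6-diene-3-carboxylate | C1C=C(C(=O)OC)[C@H]2C(OC)(OC)[C@@H]1C(c1ccc(OC)c(OC)c1)=C2 | intermediate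
13 | methyl (4S,5S)-6-(3,4-dimethoxyphenyl)-8-oxobicyclo[3.2.1]octa-2,6-diene-3-carboxylate | C1C=C(C(=O)OC)[C@H]2C(=O)[C@@H]1C(c1ccc(OC)c(OC)c1)=C2 | intermediate
14 | 1-iodo-3,5-dimethoxybenzene | COc1cc(I)cc(OC)c1 | starting material
15 | methyl (4S,5S,6S,7S)-6-endo-(3,4-dimethoxyphenyl)-7-exo-(3,5-dimethoxyphenyl)-8-oxobicyclo[3.2.1]oct-2-ene-3-carboxylate | C1C=C(C(=O)OC)[C@H]2C(=O)[C@@H]1[C@@H](c1ccc(OC)c(OC)c1)[C@@H]2c1cc(OC)cc(OC)c1 | intermediate
16 | methyl (4S,5R,6S,7S)-6-endo-(3,4-dimethoxyphenyl)-7-exo-(3,5-dimethoxyphenyl)-1,8-dioxobicyclo[3.2.1]oct-2-ene-3-carboxylate | O=C1C=C(C(=O)OC)[C@H]2C(=O)[C@@H]1[C@@H](c1ccc(OC)c(OC)c1)[C@@H]2c1cc(OC)cc(OC)c1 | intermediate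
17 | 6-endo-(3,4-dimethoxyphenyl)-7-exo-(3,5-dimethoxyphenyl)-3-(hydroxymethyl)bicyclo[3.2.1]oct-2-ene-1,8-diol (C1 and C8 undefined) | OC1C=C(CO)[C@H]2C(O)[C@@H]1[C@@H](c1ccc(OC)c(OC)c1)[C@@H]2c1cc(OC)cc(OC)c1 | intermediate
18 | 6-endo-(3,4-dimethoxyphenyl)-7-exo-(3,5-dimethoxyphenyl)-1,8-dihydroxybicyclo[3.2.1]oct-2-ene-3-carbaldehyde (C1 and C8 undefined) | OC1C=C(C=O)[C@H]2C(O)[C@@H]1[C@@H](c1ccc(OC)c(OC)c1)[C@@H]2c1cc(OC)cc(OC)c1 | intermediate
19 | 3,4-dimethoxybenzyl chloride | COc1ccc(CCl)cc1OC | starting material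
20 | diethyl (3,4-dimethoxybenzyl)phosphonate | CCOP(=O)(Cc1ccc(OC)c(OC)c1)OCC | intermediate
21 | potassium phosphonate carbanion of 20 | CCOP(=O)([CH-]c1ccc(OC)c(OC)c1)OCC.[K+] | intermediate
22 | 3-[(E)-2-(3,4-dimethoxyphenyl)ethenyl]-6-endo-(3,4-dimethoxyphenyl)-7-exo-(3,5-dimethoxyphenyl)bicyclo[3.2.1]oct-2-ene-1,8-diol (C1 and C8 undefined) | OC1C=C(/C=C/c2ccc(OC)c(OC)c2)[C@H]2C(O)[C@@H]1[C@@H](c1ccc(OC)c(OC)c1)[C@@H]2c1cc(OC)cc(OC)c1 | intermediate
23 | (4S,5R,6S,7S)-3-[(E)-2-(3,4-dimethoxyphenyl)ethenyl]-6-endo-(3,4-dimethoxyphenyl)-7-exo-(3,5-dimethoxyphenyl)bicyclo[3.2.1]oct-2-ene-1,8-dione | O=C1C=C(/C=C/c2ccc(OC)c(OC)c2)[C@H]2C(=O)[C@@H]1[C@@H](c1ccc(OC)c(OC)c1)[C@@H]2c1cc(OC)cc(OC)c1 | intermediate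
24 | CNP0285027.2 | O=C1C=C(/C=C/c2ccc(O)c(O)c2)[C@H]2C(=O)[C@@H]1[C@@H](c1ccc(O)c(O)c1)[C@@H]2c1cc(O)cc(O)c1 | target

Total step count: 16. Longest linear sequence: 12 steps (1–3, 7–12, 14–16).

Steps most likely to fail

Step 7. The carbenoid may attack the electron-rich aryl-substituted C5=C6 bond, which would turn the bridge the wrong way round. It may also be captured by a ketal oxygen. A third possibility is that it approaches the diene too slowly past the ketal methoxy group, so that 10 is lost to pyrazole formation and carbene dimerisation.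

The fallback keeps the aryl donor out of the cycloaddition; it sets out from 2 and returns at 12.
- LiN(i-Pr)2 and then N-phenylbis(trifluoromethanesulfonimide) (THF, −78 °C) convert 2 into 3,3-dimethoxycyclopenta-1,4-dien-1-yl trifluoromethanesulfonate F1. Its triflate-bearing alkene is both hindered and electron-poor.
- With 10 and the same dirhodium catalyst (as the enantiomer that delivers F3), only the C4=C7 bond can then react. This leads through the triflyloxy cis-divinylcyclopropane F2 to methyl (4S,5S)-8,8-dimethoxy-6-(trifluoromethylsulfonyloxy)bicyclo[3.2.1]octa-2,6-diene-3-carboxylate F3.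
- Suzuki–Miyaura coupling of F3 with 3,4-dimethoxyphenylboronic acid (Pd(PPh3)4, K2CO3, dioxane/H2O) gives 12.

Step 9. Migratory insertion into the trisubstituted alkene may be so slow that formate merely reduces the aryl iodide. Insertion at the enoate may compete, or 13 may lose CO on prolonged heating.

The fallback separates the two bond formations; it sets out from 12 and returns at 15.
- With the ketal still in place, BH3·THF (0 °C) and then NaBO3·4H2O hydroborate the styrene bond faster than the electron-poor enoate. Boron goes to C7 and hydrogen to C6, both syn from the exo face. The product is methyl 6-endo-(3,4-dimethoxyphenyl)-7-exo-hydroxy-8,8-dimethoxybicyclo[3.2.1]oct-2-ene-3-carboxylate F4, which already holds the endo C6 aryl group.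
- Oxalyl chloride and then water give the corresponding C7 hydrogen oxalate F5.
- Decarboxylative nickel/photoredox coupling follows, with 1-bromo-3,5-dimethoxybenzene (Ir[dF(CF3)ppy]2(dtbbpy)PF6, NiCl2(dme), dtbbpy, CsHCO3, blue light). The C7 radical should be captured on the exo face, anti to the neighbouring endo aryl group. This gives methyl 6-endo-(3,4-dimethoxyphenyl)-7-exo-(3,5-dimethoxyphenyl)-8,8-dimethoxybicyclo[3.2.1]oct-2-ene-3-carboxylate F6.
- Hydrolysis as in step 8 leads to 15.

Step 10. Hydrogen abstraction from the tertiary benzylic C6–H and C7–H bonds of the electron-rich arenes, or peroxide addition to the strained C8 ketone, may compete with abstraction at C1.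

The fallback replaces the radical oxidation by an ionic one; it sets out from 15 and returns at 17.
- LiN(i-Pr)2 (THF, −78 °C) removes a C1 hydrogen. PhSeCl then traps the extended enolate at its α-carbon C3, giving methyl 6-endo-(3,4-dimethoxyphenyl)-7-exo-(3,5-dimethoxyphenyl)-8-oxo-3-(phenylselanyl)bicyclo[3.2.1]oct-1-ene-3-carboxylate F7.
- Oxidation with H2O2/pyridine gives an allylic selenoxide without a syn β-hydrogen. It undergoes the [2,3]-sigmatropic shift, which delivers oxygen to C1 and restores C2=C3. The product is methyl 6-endo-(3,4-dimethoxyphenyl)-7-exo-(3,5-dimethoxyphenyl)-1-hydroxy-8-oxobicyclo[3.2.1]oct-2-ene-3-carboxylate F8.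
- Reduction with i-Bu2AlH as in step 11 gives 17.

Further compounds
F1 | step 7 | 3,3-dimethoxycyclopenta-1,4-dien-1-yl trifluoromethanesulfonate | COC1(OC)C=CC(OS(=O)(=O)C(F)(F)F)=C1
F2 | step 7 | triflyloxy cis-divinylcyclopropane (transient) | C=C[C@@]1(C(=O)OC)[C@H]2C(OC)(OC)C=C(OS(=O)(=O)C(F)(F)F)[C@@H]12
F3 | step 7 | methyl (4S,5S)-8,8-dimethoxy-6-(trifluoromethylsulfonyloxy)bicyclo[3.2.1]octa-2,6-diene-3-carboxylate | C1C=C(C(=O)OC)[C@H]2C(OC)(OC)[C@@H]1C(OS(=O)(=O)C(F)(F)F)=C2
F4 | step 9 | methyl 6-endo-(3,4-dimethoxyphenyl)-7-exo-hydroxy-8,8-dimethoxybicyclo[3.2.1]oct-2-ene-3-carboxylate | C1C=C(C(=O)OC)[C@H]2C(OC)(OC)[C@@H]1[C@@H](c1ccc(OC)c(OC)c1)[C@@H]2O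
F5 | step 9 | C7 hydrogen oxalate of F4 | C1C=C(C(=O)OC)[C@H]2C(OC)(OC)[C@@H]1[C@@H](c1ccc(OC)c(OC)c1)[C@@H]2OC(=O)C(=O)O
F6 | step 9 | methyl 6-endo-(3,4-dimethoxyphenyl)-7-exo-(3,5-dimethoxyphenyl)-8,8-dimethoxybicyclo[3.2.1]oct-2-ene-3-carboxylate | C1C=C(C(=O)OC)[C@H]2C(OC)(OC)[C@@H]1[C@@H](c1ccc(OC)c(OC)c1)[C@@H]2c1cc(OC)cc(OC)c1
F7 | step 10 | methyl 6-endo-(3,4-dimethoxyphenyl)-7-exo-(3,5-dimethoxyphenyl)-8-oxo-3-(phenylselanyl)bicyclo[3.2.1]oct-1-ene-3-carboxylate (C3 undefined) | C1=CC(C(=O)OC)([Se]c3ccccc3)[C@H]2C(=O)[C@@H]1[C@@H](c1ccc(OC)c(OC)c1)[C@@H]2c1cc(OC)cc(OC)c1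
F8 | step 10 | methyl 6-endo-(3,4-dimethoxyphenyl)-7-exo-(3,5-dimethoxyphenyl)-1-hydroxy-8-oxobicyclo[3.2.1]oct-2-ene-3-carboxylate (C1 undefined) | OC1C=C(C(=O)OC)[C@H]2C(=O)[C@@H]1[C@@H](c1ccc(OC)c(OC)c1)[C@@H]2c1cc(OC)cc(OC)c1
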